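You cannot read these flasks as starting material simply turning into target over a free catalyst: in a closed flask, Friday's run at its last reading shows 83.9 % of the charge in those two forms.

| flask | starting material | free catalyst | remark | time |
|---|---|---|---|---|
| Friday's | 2.5 mM | 5.2 mol% | run made earlier |  |
| Wednesday's | 19 mM | 5.2 mol% | run made earlier |  |
| Monday's | 10 mM | 5.9 mol% | run made earlier |  |
| zeta | 30 mM | 1.5 mol% |  | 10 h |
| eta | 3.0 mM | 1.5 mol% |  | 10 h |
| delta | 10 mM | 5.2 mol% |  | 10 h |
| alpha | 3.0 mM | 20 mol% |  | 10 h |

| run | time / h | target / % | starting material / % |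
|---|---|---|---|
| Friday's | 0.250 | 0.7 | 97.0 |
| Friday's | 0.833 | 6.2 | 90.6 |
| Friday's | 1.33 | 8.4 | 84.8 |
| Friday's | 2.00 | 12.5 | 79.2 |
| Friday's | 3.00 | 17.6 | 70.3 |
| Friday's | 4.00 | 22.4 | 63.8 |
| Friday's | 5.00 | 25.9 | 58.0 |
| Wednesday's | 0.667 | 16.1 | 63.2 |
| Wednesday's | 1.33 | 28.0 | 44.2 |
| Wednesday's | 2.00 | 35.0 | 33.4 |
| Wednesday's | 3.00 | 43.2 | 21.0 |
| Wednesday's | 4.00 | 48.5 | 15.7 |
| Wednesday's | 5.00 | 52.7 | 10.1 |
| Monday's | 1.00 | 18.9 | 65.0 |
| Monday's | 2.00 | 32.3 | 45.0 |
| Monday's | 3.00 | 40.2 | 35.0 |
| Monday's | 4.00 | 46.3 | 24.5 |
| Monday's | 5.00 | 51.6 | 19.3 |

(each reading ± 0.5 percentage points)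



- all flasks from highest to lowest amount of target, in percent of the starting material charged, at 10 h (zeta / eta / delta / alpha)
- the amount of target, in percent of the starting material charged of the flask you put first, at 10 h
- the amount of target, in percent of the starting material charged of the flask you put last, at 10 h

1. Call the missing part the loss: 16.1 % in Friday's run and 37.2 % in Wednesday's, both at the last reading. Target over loss is the branch ratio, a selectivity factor: 1.61 on Friday, 1.42 on Wednesday.

2. These two runs share a loading, and [starting material] differs by a factor 7.60, yet the ratio stays near. You expect that if target goes with [free catalyst][starting material] and loss with [starting material] squared: what remains is [free catalyst]/[starting material], the loading.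

3. So scale Friday's ratio by loading. Alpha's ratio becomes 6.19, and its share is 86.1 %. This target share is the fraction of used starting material that ends as target, ratio over ratio plus one. Delta, at Friday's loading, has 61.7 %; eta and zeta have 31.7 %.

4. Now the speed. Friday's pseudo-first-order constant is 0.109 /h. Split by share, 0.0672 /h is catalytic and 0.0418 /h is loss. The first scales with [free catalyst], the second with [starting material]. Eta then has 0.0734 /h, uses 52.0 %, and makes 16.5 %. Alpha's catalytic constant, scaled likewise, is 0.310 /h.

5. That last scaling is the weak link. Monday's run has 0.590 mM of free catalyst against alpha's 0.600 mM, and it reads 0.210 /h catalytic, less than the scaled value. Taking Monday's value, alpha has 0.260 /h, uses 92.6 %, and makes 79.7 %.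

6. For the order: Monday's run, near delta's recipe, had used 80.7 % by its last reading, which at delta's share is 49.8 %, above zeta's share. Zeta has eta's share, the loading being the same, but 0.450 mM of free catalyst against eta's 0.0450 mM, so by step 4 its constant is 0.734 /h against 0.0734 /h: zeta uses more of its charge, and at equal share it stands above eta. I commit to alpha, delta, zeta, eta.

The forecast, whose grounds open with “The mass balance gap points to two parallel channels”, gives alpha > delta > zeta > eta, with alpha at 79 % (75 % to 83 %) and eta at 17.6 % (15 % to 21 %).

The flasks give alpha > delta > zeta > eta, with alpha at 82.2 % and eta at 16.6 %.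

    2 starting material → self-condensation product (k = 0.00298 /M/s)
    starting material + free catalyst → catalyst intermediate (k = 0.162 /M/s)
    catalyst intermediate ⇌ free catalyst + target (K = 0.0100 M, k = 0.00452 /s)

With 4.6 % of starting material left in alpha at 10.0 h, the target share gives 82.1 %. Two steps together hold alpha below full yield: the run without self-condensation reaches 89.9 %, and the run without free catalyst + target falling back to catalyst intermediate reaches 88.5 %.

Take alpha's recipe at 7.5 mM: the loading is the same, so the reckoning keeps the target share at 86.1 %, and with 0.28 % left it gives 85.9 %. That neighbour flask computes to 81.5 %, which is 4.3 percentage points lower.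

(The readings are simulated on assumed constants; noise was put on by code.)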